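In a one-step world E and L make J and G, one for one, and every J is read as Z, so the Z at the end equals the smaller of the two charges. L is then the limiting reagent wherever its charge lies below that of E.

| flask | E | L | remark | time |
|---|---|---|---|---|
| Friday's | 0.050 M (in portions, 4) | 0.18 M | run made earlier; portions every 25 min |  |
| larch | 0.050 M (in portions, 4) | 0.120 M | the portions of E follow each other after 25 min, the first at the start | 25 h |
| ash | 0.080 M (in portions, 4) | 0.120 M | the portions of E follow each other after 25 min, the first at the start | 25 h |
| cedar | 0.12 M (in portions, 4) | 0.120 M | the portions of E follow each other after 25 min, the first at the start | 25 h |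
| alder | 0.20 M (in portions, 4) | 0.120 M | the portions of E follow each other after 25 min, the first at the start | 25 h |

Friday's run (percent of the E charged)

| time / h | Z / % |
|---|---|
| 1.33 | 24.1 |
| 2.50 | 38.6 |
| 4.00 | 38.4 |
| 5.00 | 35.5 |

(scatter of a reading: 1 percentage point)

- a species is counted by the E in it: one X counts as two
- the earlier runs were read with a standard deviation of 1 percentage point
- steps that have been proposed: E + L -> J + G; J <-> Q; E + J -> X; J <-> Z
- "hardly changes" means that all values lie within two and a half points (for a concentration: within two and a half percent of the largest)

- [Z] at the end for larch, ash, cedar, alder, in this order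
- how the row runs (rises all the way / rises, then falls / falls all the way / falls, then rises / hardly changes)

I compared the charges in powers of ten. The logarithm of L over E was 0.380 in larch and −0.222 in alder, and it crossed zero at cedar, where the charges are equal. On this first step alone the row would rise to cedar and stay level.

Friday's run refuted that world, since Z, with L charged more heavily than E, was read no higher than 38.6 %, at 2.50 h, and the reading of 38.4 % at 4.00 h lay within the scatter of it, so the readings place a maximum of Z somewhere between those times without giving its height exactly.

So I added the second process, J passing on to Z and Q. Z lost 2.9 percentage points in the last hour, so I took the last reading, 35.5 % at 5.00 h, with its scatter of 1 point, as the ceiling share, the highest part of the smaller charge that I expected to remain as Z. Each flask's ceiling was therefore: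

ceiling = share × smaller charge

larch: 0.0177 M
ash: 0.0284 M
cedar: 0.0426 M
alder: 0.0426 M

Then I added the last process, E meeting J to give X. In alder E exceeds L by 0.0800 M, and if all of that E consumed J, the pool of J, Z and Q would shrink:

pool = 2 × L − E = 0.0400 M, and with the share, Z = 0.0142 M

I therefore expected alder between that figure and its ceiling, below cedar, and the other flasks just under their ceilings.

The forecast gave 0.012 M, 0.019 M, 0.022 M and 0.01 M, so that the row rises, then falls, saying “Once E exceeds L, stoichiometry bites”. These numbers differ from mine: its cedar value stands lower than my ceiling.

    E + L → J + G (k = 6.10 M⁻¹ h⁻¹)
    J ⇌ Q (K = 10.0, k = 2.60 h⁻¹)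
    E + J → X (k = 1.30 M⁻¹ h⁻¹)
    J ⇌ Z (K = 5.10, k = 6.50 h⁻¹)

The flasks gave 0.0156 M, 0.0247 M, 0.0344 M and 0.0322 M, so the row rises, then falls, turning at 0.14 M of E. At 25.0 h alder held more X than larch, 17.2 % against 1.39 % of the E charged. Alder's Z stayed under its ceiling, at 75.6 % of 0.0426 M. Larch's Z reached 87.9 % of its 0.0177 M.

All runs were computed from invented constants.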